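**Retrosynthetic overview** (rings lettered A to F from the 2,4,6-trihydroxyphenoxy end)
- Target 39 comes from global O-demethylation of pentadecamethyl ether 38. 38 comes from Ullmann C–O coupling of the ring C C6–OH of ABC phenol 30 with DEF bromide 37. 37 is made by two Chan–Lam couplings on 4-bromo-2,6-dimethoxyphenol (ring F to E, then EF to D).
- The strategy rests on ring B: O–ring A on C1 (an oxygen that sits between two oxygenated carbons of ring A), OH on C3 and C5, and on C4 an oxygen flanked on both sides that leads to ring C C1 beside C6–O. Ring B is therefore built, not coupled.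
- Ring B is cut into C1–C2 (aryl ethynyl ether 7 carrying ring A) and C3–C6 (vinylketene from diazo enone 23, which already carries O–ring C on C4 and OMe on C5). The bonds formed are C3–C2, C1–C6 and C3–C4.
- 7 comes from 2,4,6-trimethoxyphenol and trichloroethylene. 23 comes from ring C phenol 14 (from 2,3,4-trimethoxybenzaldehyde by Dakin, ortho-formylation, benzylation, Dakin) by addition–elimination on tosyloxyacrylate 18, saponification and diazomethane acylation.
- Ring order: rings A, C, D, E and F enter as bought benzenes; ring B is the only ring formed, in step 11.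

Key step: step 11

Remark: the target has no stereocentre, so only constitution and the enol ether geometry of the intermediates need control; 2,4,6-trimethoxyphenol, 4-bromo-2,6-dimethoxyphenol and 3,4,5-trimethoxyphenylboronic acid are taken as commercial.

**Route**

Step 1
Reactants: 1 2,4,6-trimethoxyphenol; 2 trichloroethylene
Product: 4 2-[(E)-1,2-dichloroethenyloxy]-1,3,5-trimethoxybenzene, via dichloroacetylene 3 (not isolated)
Conditions: K2CO3, DMF, 70 °C
Reagents that add atoms: none
Why: Base-induced loss of HCl from trichloroethylene gives dichloroacetylene, to which the phenoxide adds anti (nucleophilic addition to a haloalkyne), so the crowded ring A oxygen is bonded to an sp carbon without any aryl coupling and the (E)-dichlorovinyl ether should result.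

Step 2
Reactants: 4 2-[(E)-1,2-dichloroethenyloxy]-1,3,5-trimethoxybenzene
Product: 7 2-(ethynyloxy)-1,3,5-trimethoxybenzene, via chloroethynyl ether 5 (not isolated), via lithium acetylide 6 (not isolated)
Conditions: n-BuLi (2.2 equiv), Et2O, −78 to −40 °C; then H2O, −78 °C; kept cold in solution and used at once in step 11
Reagents that add atoms: none
Why: Dehydrochlorination to the chloroalkynyl ether followed by lithium–chlorine exchange is the standard dichlorovinyl ether route to ynol ethers, and cold protonation should give the terminal aryl ethynyl ether, which has no β-hydrogen for retro-ene loss of ketene.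

Step 3
Reactants: 8 2,3,4-trimethoxybenzaldehyde
Product: 10 2,3,4-trimethoxyphenol, via aryl formate 9 (not isolated)
Conditions: mCPBA, CH2Cl2, 0 °C to rt; then Et3N (cat.), MeOH, rt
Reagents that add atoms: 3-chloroperoxybenzoic acid (mCPBA), OOC(=O)c1cccc(Cl)c1
Why: Dakin-type Baeyer–Villiger oxidation, in which the ortho/para-alkoxylated aryl group migrates in the Criegee intermediate and the aryl formate is cleaved by base-catalysed methanolysis.

Step 4
Reactants: 10 2,3,4-trimethoxyphenol
Product: 11 2-hydroxy-3,4,5-trimethoxybenzaldehyde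
Conditions: MgCl2, Et3N, (CH2O)n, MeCN, reflux; then 1 M HCl
Reagents that add atoms: paraformaldehyde (as formaldehyde), C=O
Why: Magnesium-mediated ortho-formylation (Casnati–Skattebøl), in which the magnesium phenoxide delivers formaldehyde to the only free ortho position and a second formaldehyde oxidises the benzylic alkoxide to the aldehyde.

Step 5
Reactants: 11 2-hydroxy-3,4,5-trimethoxybenzaldehyde
Product: 12 2-(benzyloxy)-3,4,5-trimethoxybenzaldehyde
Conditions: BnBr, K2CO3, DMF, 50 °C
Reagents that add atoms: benzyl bromide, BrCc1ccccc1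
Why: Williamson etherification of the salicylaldehyde phenoxide; this oxygen becomes the masked C6–O of ring C.

Step 6
Reactants: 12 2-(benzyloxy)-3,4,5-trimethoxybenzaldehyde
Product: 14 2-(benzyloxy)-3,4,5-trimethoxyphenol, via aryl formate 13 (not isolated)
Conditions: mCPBA, CH2Cl2, 0 °C to rt; then Et3N (cat.), MeOH, rt
Reagents that add atoms: 3-chloroperoxybenzoic acid (mCPBA), OOC(=O)c1cccc(Cl)c1
Why: Second Dakin-type Baeyer–Villiger oxidation; the ortho-benzyloxy and para-methoxy groups favour aryl over hydride migration and the benzyl ether is inert to peracid, giving the ring C phenol whose OH becomes O–ring B.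

Step 7
Reactants: 15 methyl methoxyacetate; 16 methyl formate
Product: 18 methyl (Z)-2-methoxy-3-(tosyloxy)prop-2-enoate, via sodium enolate 17 (not isolated)
Conditions: NaH, THF, 0 °C to rt; evaporate; TsCl, THF/DMF, 0 °C to rt
Reagents that add atoms: p-toluenesulfonyl chloride, Cc1ccc(cc1)S(Cl)(=O)=O
Why: Crossed Claisen formylation (the formate cannot enolise and the ester has a single α-position) followed by O-sulfonylation of the enolate, expected to place the β-oxygen anti to the ester as in O-alkylation of α-formyl ester enolates.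

Step 8
Reactants: 14 2-(benzyloxy)-3,4,5-trimethoxyphenol; 18 methyl (Z)-2-methoxy-3-(tosyloxy)prop-2-enoate
Product: 19 methyl (Z)-3-[2-(benzyloxy)-3,4,5-trimethoxyphenoxy]-2-methoxyprop-2-enoate
Conditions: Cs2CO3, MeCN, 50 °C
Reagents that add atoms: none
Why: Conjugate addition–elimination (vinylic substitution) of the phenoxide at C3 of the β-sulfonyloxyacrylate forms the ring C–O–vinyl bond at an unhindered sp2 CH; the ester-stabilised adduct should expel tosylate to give the isomer with aryloxy anti to the ester (Z).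

Step 9
Reactants: 19 methyl (Z)-3-[2-(benzyloxy)-3,4,5-trimethoxyphenoxy]-2-methoxyprop-2-enoate
Product: 21 (Z)-3-[2-(benzyloxy)-3,4,5-trimethoxyphenoxy]-2-methoxyprop-2-enoic acid, via lithium carboxylate 20 (not isolated)
Conditions: LiOH, THF/H2O, rt; then 1 M HCl to pH 3, 0 °C
Reagents that add atoms: lithium hydroxide, [Li+].[OH-]
Why: Ester saponification, as used routinely on β-aryloxyacrylates, whose donor-substituted C=C is a poor Michael acceptor for hydroxide.

Step 10
Reactants: 21 (Z)-3-[2-(benzyloxy)-3,4,5-trimethoxyphenoxy]-2-methoxyprop-2-enoic acid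
Product: 23 (Z)-4-[2-(benzyloxy)-3,4,5-trimethoxyphenoxy]-1-diazo-3-methoxybut-3-en-2-one, via acid chloride 22 (not isolated)
Conditions: (COCl)2, DMF (cat.), CH2Cl2, 0 °C; evaporate; CH2N2 (3 equiv), Et2O/THF, 0 °C
Reagents that add atoms: diazomethane, C=[N+]=[N-]
Why: Arndt–Eistert-type acylation of diazomethane by the acid chloride, with excess diazomethane taking up HCl; the trisubstituted, donor-substituted alkene should not undergo dipolar cycloaddition, and the aryloxy group anti to the acyl group cannot close to a chromone.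

Step 11
Reactants: 7 2-(ethynyloxy)-1,3,5-trimethoxybenzene (2 equiv); 23 (Z)-4-[2-(benzyloxy)-3,4,5-trimethoxyphenoxy]-1-diazo-3-methoxybut-3-en-2-one
Product: 28 2-[2-(benzyloxy)-3,4,5-trimethoxyphenoxy]-3-methoxy-5-(2,4,6-trimethoxyphenoxy)phenol, via vinylketene 24 (not isolated), via vinylcyclobutenone 25 (not isolated), via dienylketene 26 (not isolated), via cyclohexadienone 27 (not isolated)
Conditions: hν (300 nm, Pyrex), ClCH2CH2Cl (degassed), rt; then 80 °C
Reagents that add atoms: none
Why: Irradiation expels N2 and the alkenyl group migrates (photochemical Wolff rearrangement) to vinylketene 24, whose ketene C=C adds [2+2] to ynol ether 7 to give 4-alkenylcyclobutenone 25; at 80 °C this opens by 4π electrocyclic cleavage to dienylketene 26, which closes and tautomerises to phenol 28. The closest known reaction is the Danheiser benzannulation in its diazo ketone (second-generation) form, established for α′-diazo enones with alkoxy- and siloxyalkynes. Ring B is closed by thermal 6π electrocyclisation of 26, which joins the ketene carbon (C3) to the enol ether CH (C4) after C3–C2 and C1–C6 were made in the cycloaddition. No stereocentre persists, since the sp3 carbons of 25 and 27 are lost on ring opening and enolisation. The step needs regioselective cycloaddition, and the oxygen lone pair of 7 makes its terminal CH the nucleophile that bonds to the ketene carbonyl carbon, which places O–ring A meta to the new OH and para to O–ring C; the (Z) enol ether keeps the aryloxy group on the outside during ring closure. Light of 300 nm through Pyrex should excite the diazo enone and not the alkoxyarenes.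

Step 12
Reactants: 28 2-[2-(benzyloxy)-3,4,5-trimethoxyphenoxy]-3-methoxy-5-(2,4,6-trimethoxyphenoxy)phenol
Product: 29 2-[2-(benzyloxy)-3,4,5-trimethoxyphenoxy]-1,3-dimethoxy-5-(2,4,6-trimethoxyphenoxy)benzene
Conditions: MeI, K2CO3, DMF, rt
Reagents that add atoms: iodomethane, CI
Why: Williamson methylation caps the new ring B phenol so that only one phenol is present in the later copper coupling.

Step 13
Reactants: 29 2-[2-(benzyloxy)-3,4,5-trimethoxyphenoxy]-1,3-dimethoxy-5-(2,4,6-trimethoxyphenoxy)benzene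
Product: 30 6-[2,6-dimethoxy-4-(2,4,6-trimethoxyphenoxy)phenoxy]-2,3,4-trimethoxyphenol
Conditions: H2 (1 atm), 10% Pd/C, EtOAc/MeOH, rt
Reagents that add atoms: none
Why: Catalytic hydrogenolysis of the benzyl ether frees the C6–OH of ring C; diaryl and methyl ethers are inert.

Step 14
Reactants: 31 4-bromo-2,6-dimethoxyphenol; 32 3,4,5-trimethoxyphenylboronic acid
Product: 33 5-bromo-1,3-dimethoxy-2-(3,4,5-trimethoxyphenoxy)benzene
Conditions: Cu(OAc)2 (1 equiv), pyridine, 4 Å MS, CH2Cl2, air, rt
Reagents that add atoms: none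
Why: Chan–Lam–Evans oxidative O-arylation, which tolerates di-ortho-substituted phenols and, being run at room temperature with divalent copper, leaves the aryl bromide untouched; the para bromine blocks oxidative phenol coupling.

Step 15
Reactants: 33 5-bromo-1,3-dimethoxy-2-(3,4,5-trimethoxyphenoxy)benzene
Product: 36 [3,5-dimethoxy-4-(3,4,5-trimethoxyphenoxy)phenyl]boronic acid, via aryllithium 34 (not isolated), via lithium borate 35 (not isolated)
Conditions: n-BuLi, THF, −78 °C; B(OiPr)3, −78 °C to rt; then 1 M HCl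
Reagents that add atoms: triisopropyl borate, CC(C)OB(OC(C)C)OC(C)C; water, O
Why: Bromine–lithium exchange, trapping of the aryllithium as the borate complex and acidic hydrolysis is the standard route from an aryl bromide to an arylboronic acid.

Step 16
Reactants: 36 [3,5-dimethoxy-4-(3,4,5-trimethoxyphenoxy)phenyl]boronic acid; 31 4-bromo-2,6-dimethoxyphenol
Product: 37 5-bromo-2-[3,5-dimethoxy-4-(3,4,5-trimethoxyphenoxy)phenoxy]-1,3-dimethoxybenzene
Conditions: Cu(OAc)2 (1 equiv), pyridine, 4 Å MS, CH2Cl2, air, rt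
Reagents that add atoms: none
Why: Second Chan–Lam–Evans O-arylation with the same chemoselectivity as step 14; the boronic acid carbon has two free ortho positions.

Step 17
Reactants: 30 6-[2,6-dimethoxy-4-(2,4,6-trimethoxyphenoxy)phenoxy]-2,3,4-trimethoxyphenol; 37 5-bromo-2-[3,5-dimethoxy-4-(3,4,5-trimethoxyphenoxy)phenoxy]-1,3-dimethoxybenzene
Product: 38 pentadecamethyl ether of the target
Conditions: CuI (20 mol %), picolinic acid (40 mol %), K3PO4, DMSO, 100 °C
Reagents that add atoms: none
Why: Ullmann-type diaryl ether synthesis with the copper/picolinic acid system developed for ortho-disubstituted phenols; the electrophilic carbon of ring D has both ortho positions free.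

Step 18
Reactants: 38 pentadecamethyl ether of the target
Product: 39 CNP0270681.0
Conditions: BBr3 (excess), CH2Cl2, −78 °C to rt; then H2O, 0 °C, under argon
Reagents that add atoms: none
Why: Lewis acid cleavage of aryl methyl ethers (boron complexation, then bromide attack at methyl) should remove all fifteen methyl groups and leave the five diaryl ether bonds, which have no sp3 carbon to attack.

**Compound list**

1 | 2,4,6-trimethoxyphenol | COc1cc(OC)c(O)c(OC)c1 | starting material
2 | trichloroethylene | ClC=C(Cl)Cl | starting material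
3 | dichloroacetylene | ClC#CCl | intermediate (not isolated)
4 | 2-[(E)-1,2-dichloroethenyloxy]-1,3,5-trimethoxybenzene | Cl/C=C(/Cl)Oc1c(OC)cc(OC)cc1OC | intermediate
5 | 2-(chloroethynyloxy)-1,3,5-trimethoxybenzene | ClC#COc1c(OC)cc(OC)cc1OC | intermediate (not isolated)
6 | lithium (2,4,6-trimethoxyphenoxy)acetylide | [Li]C#COc1c(OC)cc(OC)cc1OC | intermediate (not isolated)
7 | 2-(ethynyloxy)-1,3,5-trimethoxybenzene (2,4,6-trimethoxyphenyl ethynyl ether) | C#COc1c(OC)cc(OC)cc1OC | intermediate
8 | 2,3,4-trimethoxybenzaldehyde | COc1ccc(C=O)c(OC)c1OC | starting material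
9 | 2,3,4-trimethoxyphenyl formate | COc1ccc(OC=O)c(OC)c1OC | intermediate (not isolated)
10 | 2,3,4-trimethoxyphenol | COc1ccc(O)c(OC)c1OC | intermediate
11 | 2-hydroxy-3,4,5-trimethoxybenzaldehyde | O=Cc1cc(OC)c(OC)c(OC)c1O | intermediate
12 | 2-(benzyloxy)-3,4,5-trimethoxybenzaldehyde | O=Cc1cc(OC)c(OC)c(OC)c1OCc1ccccc1 | intermediate
13 | 2-(benzyloxy)-3,4,5-trimethoxyphenyl formate | O=COc1cc(OC)c(OC)c(OC)c1OCc1ccccc1 | intermediate (not isolated)
14 | 2-(benzyloxy)-3,4,5-trimethoxyphenol | Oc1cc(OC)c(OC)c(OC)c1OCc1ccccc1 | intermediate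
15 | methyl methoxyacetate | COCC(=O)OC | starting material
16 | methyl formate | COC=O | starting material
17 | sodium (Z)-2,3-dimethoxy-3-oxoprop-1-en-1-olate (drawn in the extended form) | COC(=O)/C(OC)=C/[O-].[Na+] | intermediate (not isolated)
18 | methyl (Z)-2-methoxy-3-(tosyloxy)prop-2-enoate | COC(=O)/C(OC)=C/OS(=O)(=O)c1ccc(C)cc1 | intermediate
19 | methyl (Z)-3-[2-(benzyloxy)-3,4,5-trimethoxyphenoxy]-2-methoxyprop-2-enoate | COC(=O)/C(OC)=C/Oc1cc(OC)c(OC)c(OC)c1OCc1ccccc1 | intermediate
20 | lithium (Z)-3-[2-(benzyloxy)-3,4,5-trimethoxyphenoxy]-2-methoxyprop-2-enoate | [Li+].[O-]C(=O)/C(OC)=C/Oc1cc(OC)c(OC)c(OC)c1OCc1ccccc1 | intermediate (not isolated)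
21 | (Z)-3-[2-(benzyloxy)-3,4,5-trimethoxyphenoxy]-2-methoxyprop-2-enoic acid | OC(=O)/C(OC)=C/Oc1cc(OC)c(OC)c(OC)c1OCc1ccccc1 | intermediate
22 | (Z)-3-[2-(benzyloxy)-3,4,5-trimethoxyphenoxy]-2-methoxyprop-2-enoyl chloride | ClC(=O)/C(OC)=C/Oc1cc(OC)c(OC)c(OC)c1OCc1ccccc1 | intermediate (not isolated)
23 | (Z)-4-[2-(benzyloxy)-3,4,5-trimethoxyphenoxy]-1-diazo-3-methoxybut-3-en-2-one | [N-]=[N+]=CC(=O)/C(OC)=C/Oc1cc(OC)c(OC)c(OC)c1OCc1ccccc1 | intermediate
24 | (Z)-4-[2-(benzyloxy)-3,4,5-trimethoxyphenoxy]-3-methoxybuta-1,3-dien-1-one | O=C=C/C(OC)=C/Oc1cc(OC)c(OC)c(OC)c1OCc1ccccc1 | intermediate (not isolated)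
25 | 4-{(Z)-2-[2-(benzyloxy)-3,4,5-trimethoxyphenoxy]-1-methoxyethenyl}-3-(2,4,6-trimethoxyphenoxy)cyclobut-2-en-1-one (racemic, transient) | O=C1C=C(Oc2c(OC)cc(OC)cc2OC)C1/C(OC)=C/Oc1cc(OC)c(OC)c(OC)c1OCc1ccccc1 | intermediate (not isolated)
26 | (3E,5Z)-6-[2-(benzyloxy)-3,4,5-trimethoxyphenoxy]-5-methoxy-3-(2,4,6-trimethoxyphenoxy)hexa-1,3,5-trien-1-one | O=C=C/C(Oc1c(OC)cc(OC)cc1OC)=C\C(OC)=C\Oc1cc(OC)c(OC)c(OC)c1OCc1ccccc1 | intermediate (not isolated)
27 | 6-[2-(benzyloxy)-3,4,5-trimethoxyphenoxy]-5-methoxy-3-(2,4,6-trimethoxyphenoxy)cyclohexa-2,4-dien-1-one (racemic, transient) | O=C1C=C(Oc2c(OC)cc(OC)cc2OC)C=C(OC)C1Oc1cc(OC)c(OC)c(OC)c1OCc1ccccc1 | intermediate (not isolated)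
28 | 2-[2-(benzyloxy)-3,4,5-trimethoxyphenoxy]-3-methoxy-5-(2,4,6-trimethoxyphenoxy)phenol (ABC trimer, free C3–OH on ring B) | Oc1cc(Oc2c(OC)cc(OC)cc2OC)cc(OC)c1Oc1cc(OC)c(OC)c(OC)c1OCc1ccccc1 | intermediate
29 | 2-[2-(benzyloxy)-3,4,5-trimethoxyphenoxy]-1,3-dimethoxy-5-(2,4,6-trimethoxyphenoxy)benzene | COc1cc(Oc2c(OC)cc(OC)cc2OC)cc(OC)c1Oc1cc(OC)c(OC)c(OC)c1OCc1ccccc1 | intermediate
30 | 6-[2,6-dimethoxy-4-(2,4,6-trimethoxyphenoxy)phenoxy]-2,3,4-trimethoxyphenol (ABC trimer, free C6–OH on ring C) | COc1cc(Oc2c(OC)cc(OC)cc2OC)cc(OC)c1Oc1cc(OC)c(OC)c(OC)c1O | intermediate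
31 | 4-bromo-2,6-dimethoxyphenol | COc1cc(Br)cc(OC)c1O | starting material
32 | 3,4,5-trimethoxyphenylboronic acid | COc1cc(B(O)O)cc(OC)c1OC | starting material
33 | 5-bromo-1,3-dimethoxy-2-(3,4,5-trimethoxyphenoxy)benzene (EF bromide) | COc1cc(Br)cc(OC)c1Oc1cc(OC)c(OC)c(OC)c1 | intermediate
34 | [3,5-dimethoxy-4-(3,4,5-trimethoxyphenoxy)phenyl]lithium | [Li]c1cc(OC)c(Oc2cc(OC)c(OC)c(OC)c2)c(OC)c1 | intermediate (not isolated)
35 | lithium [3,5-dimethoxy-4-(3,4,5-trimethoxyphenoxy)phenyl]triisopropoxyborate | [Li+].CC(C)O[B-](OC(C)C)(OC(C)C)c1cc(OC)c(Oc2cc(OC)c(OC)c(OC)c2)c(OC)c1 | intermediate (not isolated)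
36 | [3,5-dimethoxy-4-(3,4,5-trimethoxyphenoxy)phenyl]boronic acid | OB(O)c1cc(OC)c(Oc2cc(OC)c(OC)c(OC)c2)c(OC)c1 | intermediate
37 | 5-bromo-2-[3,5-dimethoxy-4-(3,4,5-trimethoxyphenoxy)phenoxy]-1,3-dimethoxybenzene (DEF bromide) | COc1cc(Br)cc(OC)c1Oc1cc(OC)c(Oc2cc(OC)c(OC)c(OC)c2)c(OC)c1 | intermediate
38 | pentadecamethyl ether of the target (ABC trimer joined through ring C C6–O to ring D C1 of the DEF trimer) | COc1cc(Oc2c(OC)cc(OC)cc2OC)cc(OC)c1Oc1cc(OC)c(OC)c(OC)c1Oc1cc(OC)c(Oc2cc(OC)c(Oc3cc(OC)c(OC)c(OC)c3)c(OC)c2)c(OC)c1 | intermediate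
39 | CNP0270681.0 | Oc1cc(O)c(Oc2cc(O)c(Oc3cc(O)c(O)c(O)c3Oc3cc(O)c(Oc4cc(O)c(Oc5cc(O)c(O)c(O)c5)c(O)c4)c(O)c3)c(O)c2)c(O)c1 | target

**Totals**

Total step count: 18. Longest linear sequence: 12 steps (steps 3 to 6, 8 to 13, 17 and 18).

**Steps most likely to fail**

First, step 11. The aryloxy group donates less than an alkoxy group and the 2,6-dimethoxylated ring A shields the alkyne, so the [2+2] cycloaddition may be too slow. The vinylketene would then be lost to dimerisation or to O-acylation of the product phenol (which a K2CO3/MeOH work-up can reverse), and the excess ynol ether may oligomerise at 80 °C. The fallback gives up the benzannulation and assembles ring B's ethers by copper coupling, setting out from 31, 1 and 10 and coming back at 29.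
- 31 is protected with MOMCl and iPr2NEt to give 5-bromo-1,3-dimethoxy-2-(methoxymethoxy)benzene F1.
- F1 is coupled with phenol 1 (CuI, picolinic acid, K3PO4, DMSO, 100 °C) to give 2-[3,5-dimethoxy-4-(methoxymethoxy)phenoxy]-1,3,5-trimethoxybenzene F2.
- HCl in MeOH frees 2,6-dimethoxy-4-(2,4,6-trimethoxyphenoxy)phenol F3.
- In parallel, 10 is iodinated ortho to its OH (I2, NaHCO3, aqueous THF) to 6-iodo-2,3,4-trimethoxyphenol F4 and benzylated (BnBr, K2CO3) to 2-(benzyloxy)-1-iodo-3,4,5-trimethoxybenzene F5.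
- Coupling of F3 with F5 under the same copper/picolinic acid conditions at 110 °C should give 29.
This fallback accepts the hindered aryl coupling that the main route avoids.

Second, step 17. Oxidative addition of the electron-rich bromide 37 and turnover of the crowded phenoxide of 30 may both be slow, leading to stalled conversion and protodebromination. The fallback switches to oxidative coupling, setting out from 37 and coming back at 38. 37 is treated with n-BuLi to give [4-{3,5-dimethoxy-4-(3,4,5-trimethoxyphenoxy)phenoxy}-3,5-dimethoxyphenyl]lithium F6, which is trapped with B(OiPr)3 as the lithium triisopropoxyborate F7 and hydrolysed with aqueous HCl to the DEF boronic acid F8. F8 is then joined to phenol 30 by Chan–Lam coupling (Cu(OAc)2, pyridine, 4 Å MS, CH2Cl2, air, rt) to give 38.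

Third, step 18. Fifteen cleavages must all go to completion while boron aryloxide aggregates precipitate, and the pyrogallol-type product may oxidise in air during isolation, so mixtures of partly methylated phenols may result. The fallback changes the endgame to capture and release, setting out from 38 and coming back at 39. The crude BBr3 product is acetylated without isolation (Ac2O, pyridine) to the pentadecaacetate of the target F9, which is stable and can be purified on silica, with partly methylated acetates separated and resubmitted. Degassed acid-catalysed methanolysis (HCl in MeOH, rt) then releases 39.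

**Further compounds**

F1 | step 11 | 5-bromo-1,3-dimethoxy-2-(methoxymethoxy)benzene | COCOc1c(OC)cc(Br)cc1OC
F2 | step 11 | 2-[3,5-dimethoxy-4-(methoxymethoxy)phenoxy]-1,3,5-trimethoxybenzene | COCOc1c(OC)cc(Oc2c(OC)cc(OC)cc2OC)cc1OC
F3 | step 11 | 2,6-dimethoxy-4-(2,4,6-trimethoxyphenoxy)phenol | Oc1c(OC)cc(Oc2c(OC)cc(OC)cc2OC)cc1OC
F4 | step 11 | 6-iodo-2,3,4-trimethoxyphenol | Oc1c(I)cc(OC)c(OC)c1OC
F5 | step 11 | 2-(benzyloxy)-1-iodo-3,4,5-trimethoxybenzene | Ic1cc(OC)c(OC)c(OC)c1OCc1ccccc1
F6 | step 17 | [4-{3,5-dimethoxy-4-(3,4,5-trimethoxyphenoxy)phenoxy}-3,5-dimethoxyphenyl]lithium | [Li]c1cc(OC)c(Oc2cc(OC)c(Oc3cc(OC)c(OC)c(OC)c3)c(OC)c2)c(OC)c1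
F7 | step 17 | lithium [4-{3,5-dimethoxy-4-(3,4,5-trimethoxyphenoxy)phenoxy}-3,5-dimethoxyphenyl]triisopropoxyborate | [Li+].CC(C)O[B-](OC(C)C)(OC(C)C)c1cc(OC)c(Oc2cc(OC)c(Oc3cc(OC)c(OC)c(OC)c3)c(OC)c2)c(OC)c1
F8 | step 17 | [4-{3,5-dimethoxy-4-(3,4,5-trimethoxyphenoxy)phenoxy}-3,5-dimethoxyphenyl]boronic acid | OB(O)c1cc(OC)c(Oc2cc(OC)c(Oc3cc(OC)c(OC)c(OC)c3)c(OC)c2)c(OC)c1
F9 | step 18 | pentadecaacetate of the target | CC(=O)Oc1cc(OC(C)=O)c(Oc2cc(OC(C)=O)c(Oc3cc(OC(C)=O)c(OC(C)=O)c(OC(C)=O)c3Oc3cc(OC(C)=O)c(Oc4cc(OC(C)=O)c(Oc5cc(OC(C)=O)c(OC(C)=O)c(OC(C)=O)c5)c(OC(C)=O)c4)c(OC(C)=O)c3)c(OC(C)=O)c2)c(OC(C)=O)c1
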